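**Plan**

1. Locants: the 2,3-dihydro-1,4-benzodioxine core is O1–C2–C3–O4 on benzo ring A, where O1 is the outer and O4 the inner oxygen of the obovatol catechol. C2 carries catechol ring C, and C3 carries C9, the exocyclic CH2O carbon.
2. Retrosynthetic cuts, in order: C9–O to the magnolol unit (Mitsunobu), then C3–O4 of the dioxane (key step), then C2–O1 (phenoxide opening of an epoxy alcohol), and last the C=C bond and the diaryl ether of the ring C cinnamyl alcohol.
3. Enabling feature: C3, which bears O4 and C9, sits between benzylic C2 and primary C9. An epoxy alcohol made from the ring C cinnamyl alcohol can therefore relay oxygen down the three-carbon chain: O1 is installed at C2, the oxygen first on C3 ends on C9 by way of a C3–C9 epoxide, and O4 replaces it at C3.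
4. Forward order: ring C aldehyde → acetonide → O-arylation → cinnamyl alcohol → epoxy alcohol; obovatol is masked at O4; the halves are joined at C2–O1; C9 is tosylated and O4 released; the dioxane (the only ring formed) closes; magnolol is attached and the acetonide removed.
5. Stereochemistry: the Sharpless epoxidation with L-(+)-tartrate sets both epoxide carbons as S. One inversion at C2 (epoxide opening) and one at C3 (ring closure) give the trans-(2R,3R) benzodioxane, and no later step touches either centre.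

Key step: step 12

Assumption: obovatol and magnolol are taken as purchasable natural products, and the outer hydroxyl of obovatol (one ortho hydrogen) is taken to be the sterically more accessible of the two.

**Route**

Step 1
Reactants: 1 3,4,5-trihydroxybenzaldehyde
Product: 2 ring C acetonide aldehyde (7-hydroxy-2,2-dimethyl-1,3-benzodioxole-5-carbaldehyde)
Conditions: 2,2-dimethoxypropane, p-TsOH·H2O (cat.), toluene, reflux (4 Å MS in a Soxhlet); aq. work-up
Reagents that add atoms: 2,2-dimethoxypropane, COC(C)(C)OC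
Why: Acid-catalysed transketalisation can bridge only two adjacent phenols, and since the triol is symmetric either pair gives the same isopropylidene ketal with one flanking hydroxyl left free, while any dimethyl acetal formed at the aldehyde should revert on aqueous work-up.

Step 2
Reactants: 2 ring C acetonide aldehyde; 3 1-allyl-4-bromobenzene
Product: 4 diaryl ether aldehyde (7-(4-allylphenoxy)-2,2-dimethyl-1,3-benzodioxole-5-carbaldehyde)
Conditions: CuI (10 mol %), N,N-dimethylglycine·HCl (30 mol %), Cs2CO3, 1,4-dioxane, 90 °C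
Reagents that add atoms: none
Why: An Ullmann-type diaryl ether synthesis catalysed by monovalent copper with an amino acid ligand couples phenols with unactivated aryl bromides at a temperature and carbonate basicity under which the aldehyde, the ketal and the allyl double bond should stay in place.

Step 3
Reactants: 4 diaryl ether aldehyde
Product: 5 ethyl (E)-3-[7-(4-allylphenoxy)-2,2-dimethyl-1,3-benzodioxol-5-yl]prop-2-enoate
Conditions: (EtO)2P(O)CH2CO2Et, NaH, THF, 0 °C to rt
Reagents that add atoms: triethyl phosphonoacetate, CCOC(=O)CP(=O)(OCC)OCC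
Why: The Horner–Wadsworth–Emmons olefination of an aryl aldehyde with a stabilised phosphonate anion should give the (E)-cinnamate, because the reversible addition funnels through the anti oxaphosphetane.

Step 4
Reactants: 5 ethyl (E)-cinnamate
Product: 6 (E)-3-[7-(4-allylphenoxy)-2,2-dimethyl-1,3-benzodioxol-5-yl]prop-2-en-1-ol
Conditions: i-Bu2AlH, CH2Cl2, −78 °C; aq. potassium sodium tartrate work-up
Reagents that add atoms: none
Why: 1,2-Reduction of the conjugated ester by the aluminium hydride at low temperature should give the allylic alcohol without touching the double bonds, the ketal or the aryl ethers.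

Step 5
Reactants: 6 (E)-cinnamyl alcohol
Product: 7 epoxy alcohol ([(2S,3S)-3-[7-(4-allylphenoxy)-2,2-dimethyl-1,3-benzodioxol-5-yl]oxiran-2-yl]methanol)
Conditions: Ti(OiPr)4 (10 mol %), L-(+)-diisopropyl tartrate (12 mol %), t-BuOOH, 4 Å MS, CH2Cl2, −20 °C
Reagents that add atoms: tert-butyl hydroperoxide, CC(C)(C)OO
Why: In the Sharpless asymmetric epoxidation the tetravalent titanium tartrate complex binds the allylic hydroxyl and, with L-(+)-tartrate, delivers oxygen to the face that gives the (2S,3S)-epoxide, as for (E)-cinnamyl alcohol itself, while the allyl double bonds have no directing hydroxyl and should not react.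

Step 6
Reactants: 8 obovatol (5-allyl-3-(4-allylphenoxy)benzene-1,2-diol)
Product: 9 O1-silyl obovatol (4-allyl-2-(4-allylphenoxy)-6-[(triisopropylsilyl)oxy]phenol)
Conditions: i-Pr3SiCl, imidazole, DMF, 0 °C
Reagents that add atoms: chlorotriisopropylsilane, CC(C)[Si](Cl)(C(C)C)C(C)C
Why: Silylation of a phenol with a bulky chlorosilane and imidazole is steered by sterics, so the silyl group should go to the outer hydroxyl (future O1) and not to the inner one, which is wedged between the aryloxy group and the other oxygen.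

Step 7
Reactants: 9 O1-silyl obovatol
Product: 10 O1-silyl O4-MOM obovatol ({[5-allyl-3-(4-allylphenoxy)-2-(methoxymethoxy)phenyl]oxy}triisopropylsilane)
Conditions: MeOCH2Cl, i-Pr2NEt, CH2Cl2, 0 °C to rt
Reagents that add atoms: chloromethyl methyl ether, COCCl
Why: Williamson-type alkylation of the remaining inner phenol (future O4) by the very reactive chloromethyl ether under an amine base installs the MOM acetal, and the bulk of the triisopropylsilyl group together with the absence of a free phenoxide should keep O-to-O silyl migration slow.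

Step 8
Reactants: 10 O1-silyl O4-MOM obovatol
Product: 11 O4-MOM obovatol (5-allyl-3-(4-allylphenoxy)-2-(methoxymethoxy)phenol)
Conditions: Bu4NF, THF, 0 °C
Reagents that add atoms: none
Why: Fluoride-induced desilylation cleaves the aryl O–Si bond, driven by the strong Si–F bond, and leaves the MOM acetal and the allyl groups alone, so only O1 is set free.

Step 9
Reactants: 7 epoxy alcohol; 11 O4-MOM obovatol
Product: 12 diol ((2S,3R)-3-[5-allyl-3-(4-allylphenoxy)-2-(methoxymethoxy)phenoxy]-3-[7-(4-allylphenoxy)-2,2-dimethyl-1,3-benzodioxol-5-yl]propane-1,2-diol)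
Conditions: NaOH (aq), 1,4-dioxane, 70 °C, argon
Reagents that add atoms: none
Why: Base-mediated SN2 opening of a trans-3-aryl-2,3-epoxy alcohol by a phenoxide occurs at the benzylic carbon with inversion, as known for 3-phenylglycidol and 2-alkoxyphenols, so the benzylic carbon (C2) should become R while the carbinol carbon (C3) keeps its S configuration.

Step 10
Reactants: 12 diol
Product: 13 primary tosylate ((2S,3R)-3-[5-allyl-3-(4-allylphenoxy)-2-(methoxymethoxy)phenoxy]-3-[7-(4-allylphenoxy)-2,2-dimethyl-1,3-benzodioxol-5-yl]-2-hydroxypropyl 4-methylbenzenesulfonate)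
Conditions: TsCl, Et3N, Bu2SnO (2 mol %), CH2Cl2, rt
Reagents that add atoms: 4-methylbenzenesulfonyl chloride, Cc1ccc(cc1)S(Cl)(=O)=O
Why: Bu2SnO-catalysed sulfonylation of a 1,2-diol runs through a stannylene acetal that activates the primary oxygen, so only C9–OH should be tosylated and the secondary C3–OH stays free.

Step 11
Reactants: 13 primary tosylate
Product: 14 phenol hydroxy tosylate ((2S,3R)-3-[5-allyl-3-(4-allylphenoxy)-2-hydroxyphenoxy]-3-[7-(4-allylphenoxy)-2,2-dimethyl-1,3-benzodioxol-5-yl]-2-hydroxypropyl 4-methylbenzenesulfonate)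
Conditions: NaHSO4·SiO2, CH2Cl2, rt
Reagents that add atoms: none
Why: Silica-supported NaHSO4 is a mild heterogeneous acid that hydrolyses phenolic MOM acetals at room temperature, under which the catechol isopropylidene ketal, the sulfonate and the benzylic aryl ether (its ionisation slowed by the oxygenated neighbouring carbon) should survive.

Step 12
Reactants: 14 phenol hydroxy tosylate
Product: 16 benzodioxane-methanol ([(2R,3R)-7-allyl-5-(4-allylphenoxy)-2-[7-(4-allylphenoxy)-2,2-dimethyl-1,3-benzodioxol-5-yl]-2,3-dihydro-1,4-benzodioxin-3-yl]methanol), via terminal epoxide phenol 15 (not isolated)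
Conditions: K2CO3, MeOH, rt to 40 °C, argon
Reagents that add atoms: none
Why: Carbonate in methanol ionises the phenol O4–H fully and the C3 hydroxyl to a small extent; the small equilibrium share of C3 alkoxide closes onto C9 with loss of tosylate (3-exo-tet, C3 keeps its S configuration) to give epoxide 15, and the ring A phenoxide then attacks C3 of this epoxide from the rear (6-exo-tet), which forms the C3–O4 bond, closes the dioxane ring and releases the C9 alkoxide. The closest known reactions are the Payne-type conversion of hydroxy sulfonates into terminal epoxides and the base-mediated cyclisation of catechol mono(glycidyl) ethers to 2-hydroxymethyl-1,4-benzodioxanes. The only new stereocentre, C3, is set by the substrate: C3 is not benzylic, so the opening should be a clean SN2 inversion (S to R), which with the untouched R centre at C2 gives the trans-(2R,3R) ring. The step needs epoxide formation to outrun direct seven-membered attack of the phenoxide on C9, and 6-exo opening at C3 to beat 7-endo opening at C9. The first should be secured by the high intrinsic rate of three-membered closure next to a β-branched, slowly displaced tosylate and by the crowded position of O4 between two ortho oxygens, the second by the six-membered ring size that the O1–C2 tether imposes. The allyl groups, diaryl ethers and acetonide are inert to carbonate.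

Step 13
Reactants: 16 benzodioxane-methanol; 17 magnolol (5,5'-diallylbiphenyl-2,2'-diol)
Product: 18 target acetonide (5,5'-diallyl-2'-{[(2R,3R)-7-allyl-5-(4-allylphenoxy)-2-[7-(4-allylphenoxy)-2,2-dimethyl-1,3-benzodioxol-5-yl]-2,3-dihydro-1,4-benzodioxin-3-yl]methoxy}biphenyl-2-ol)
Conditions: PPh3, DIAD, THF, 0 °C to rt (17 in threefold excess)
Reagents that add atoms: none
Why: Mitsunobu etherification of the unhindered primary alcohol with a phenol forms the C9–O aryl ether without touching either stereocentre, and the excess of the symmetric bisphenol should keep double alkylation low.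

Step 14
Reactants: 18 target acetonide
Product: 19 CNP0231734.1 (5-[(2R,3R)-7-allyl-5-(4-allylphenoxy)-3-{[(5,5'-diallyl-2'-hydroxybiphenyl-2-yl)oxy]methyl}-2,3-dihydro-1,4-benzodioxin-2-yl]-3-(4-allylphenoxy)benzene-1,2-diol)
Conditions: 2 M HCl (aq), THF/MeOH, 50 °C, argon
Reagents that add atoms: none
Why: Acid-catalysed hydrolysis of the catechol isopropylidene ketal releases acetone and the free catechol, and dilute aqueous acid should neither add to the allyl groups nor disturb the trans-benzodioxane, which is the more stable ring isomer.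

**Compound list**

1 | 3,4,5-trihydroxybenzaldehyde | O=Cc1cc(O)c(O)c(O)c1 | starting material
2 | 7-hydroxy-2,2-dimethyl-1,3-benzodioxole-5-carbaldehyde | O=Cc1cc(O)c2OC(C)(C)Oc2c1 | intermediate
3 | 1-allyl-4-bromobenzene | C=CCc1ccc(Br)cc1 | starting material
4 | 7-(4-allylphenoxy)-2,2-dimethyl-1,3-benzodioxole-5-carbaldehyde | O=Cc1cc(Oc2ccc(CC=C)cc2)c2OC(C)(C)Oc2c1 | intermediate
5 | ethyl (E)-3-[7-(4-allylphenoxy)-2,2-dimethyl-1,3-benzodioxol-5-yl]prop-2-enoate | CCOC(=O)/C=C/c1cc(Oc2ccc(CC=C)cc2)c2OC(C)(C)Oc2c1 | intermediate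
6 | (E)-3-[7-(4-allylphenoxy)-2,2-dimethyl-1,3-benzodioxol-5-yl]prop-2-en-1-ol | OC/C=C/c1cc(Oc2ccc(CC=C)cc2)c2OC(C)(C)Oc2c1 | intermediate
7 | [(2S,3S)-3-[7-(4-allylphenoxy)-2,2-dimethyl-1,3-benzodioxol-5-yl]oxiran-2-yl]methanol | OC[C@@H]1O[C@H]1c1cc(Oc2ccc(CC=C)cc2)c2OC(C)(C)Oc2c1 | intermediate
8 | obovatol, 5-allyl-3-(4-allylphenoxy)benzene-1,2-diol | C=CCc1cc(O)c(O)c(Oc2ccc(CC=C)cc2)c1 | starting material
9 | 4-allyl-2-(4-allylphenoxy)-6-[(triisopropylsilyl)oxy]phenol | C=CCc1cc(O[Si](C(C)C)(C(C)C)C(C)C)c(O)c(Oc2ccc(CC=C)cc2)c1 | intermediate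
10 | {[5-allyl-3-(4-allylphenoxy)-2-(methoxymethoxy)phenyl]oxy}triisopropylsilane | C=CCc1cc(O[Si](C(C)C)(C(C)C)C(C)C)c(OCOC)c(Oc2ccc(CC=C)cc2)c1 | intermediate
11 | 5-allyl-3-(4-allylphenoxy)-2-(methoxymethoxy)phenol | C=CCc1cc(O)c(OCOC)c(Oc2ccc(CC=C)cc2)c1 | intermediate
12 | (2S,3R)-3-[5-allyl-3-(4-allylphenoxy)-2-(methoxymethoxy)phenoxy]-3-[7-(4-allylphenoxy)-2,2-dimethyl-1,3-benzodioxol-5-yl]propane-1,2-diol | OC[C@H](O)[C@H](Oc1cc(CC=C)cc(Oc2ccc(CC=C)cc2)c1OCOC)c1cc(Oc2ccc(CC=C)cc2)c2OC(C)(C)Oc2c1 | intermediate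
13 | (2S,3R)-3-[5-allyl-3-(4-allylphenoxy)-2-(methoxymethoxy)phenoxy]-3-[7-(4-allylphenoxy)-2,2-dimethyl-1,3-benzodioxol-5-yl]-2-hydroxypropyl 4-methylbenzenesulfonate | Cc1ccc(cc1)S(=O)(=O)OC[C@H](O)[C@H](Oc1cc(CC=C)cc(Oc2ccc(CC=C)cc2)c1OCOC)c1cc(Oc2ccc(CC=C)cc2)c2OC(C)(C)Oc2c1 | intermediate
14 | (2S,3R)-3-[5-allyl-3-(4-allylphenoxy)-2-hydroxyphenoxy]-3-[7-(4-allylphenoxy)-2,2-dimethyl-1,3-benzodioxol-5-yl]-2-hydroxypropyl 4-methylbenzenesulfonate | Cc1ccc(cc1)S(=O)(=O)OC[C@H](O)[C@H](Oc1cc(CC=C)cc(Oc2ccc(CC=C)cc2)c1O)c1cc(Oc2ccc(CC=C)cc2)c2OC(C)(C)Oc2c1 | intermediate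
15 | 4-allyl-2-(4-allylphenoxy)-6-{(R)-[7-(4-allylphenoxy)-2,2-dimethyl-1,3-benzodioxol-5-yl][(2S)-oxiran-2-yl]methoxy}phenol | C=CCc1ccc(Oc2cc([C@@H](Oc3cc(CC=C)cc(Oc4ccc(CC=C)cc4)c3O)[C@@H]3CO3)cc3OC(C)(C)Oc23)cc1 | intermediate
16 | [(2R,3R)-7-allyl-5-(4-allylphenoxy)-2-[7-(4-allylphenoxy)-2,2-dimethyl-1,3-benzodioxol-5-yl]-2,3-dihydro-1,4-benzodioxin-3-yl]methanol | C=CCc1ccc(Oc2cc([C@H]3Oc4cc(CC=C)cc(Oc5ccc(CC=C)cc5)c4O[C@@H]3CO)cc3OC(C)(C)Oc23)cc1 | intermediate
17 | magnolol, 5,5'-diallylbiphenyl-2,2'-diol | C=CCc1ccc(O)c(-c2cc(CC=C)ccc2O)c1 | starting material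
18 | 5,5'-diallyl-2'-{[(2R,3R)-7-allyl-5-(4-allylphenoxy)-2-[7-(4-allylphenoxy)-2,2-dimethyl-1,3-benzodioxol-5-yl]-2,3-dihydro-1,4-benzodioxin-3-yl]methoxy}biphenyl-2-ol | C=CCc1ccc(Oc2cc([C@H]3Oc4cc(CC=C)cc(Oc5ccc(CC=C)cc5)c4O[C@@H]3COc3ccc(CC=C)cc3-c3cc(CC=C)ccc3O)cc3OC(C)(C)Oc23)cc1 | intermediate
19 | CNP0231734.1, 5-[(2R,3R)-7-allyl-5-(4-allylphenoxy)-3-{[(5,5'-diallyl-2'-hydroxybiphenyl-2-yl)oxy]methyl}-2,3-dihydro-1,4-benzodioxin-2-yl]-3-(4-allylphenoxy)benzene-1,2-diol | C=CCc1ccc(Oc2cc([C@H]3Oc4cc(CC=C)cc(Oc5ccc(CC=C)cc5)c4O[C@@H]3COc3ccc(CC=C)cc3-c3cc(CC=C)ccc3O)cc(O)c2O)cc1 | target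

**Step count and risks**

Total: 14 steps. Longest linear sequence: 11 steps (steps 1–5 and 9–14, from 3,4,5-trihydroxybenzaldehyde); the ring A branch (steps 6–8) joins at step 9.

Steps most likely to fail:

Step 12. The relay may be short-circuited by direct seven-membered displacement of the tosylate by the phenoxide, or by 7-endo opening of the epoxide at C9, which would give a ring-expanded isomer. The fallback closes the same C3–O4 bond by intramolecular Mitsunobu etherification; it sets out from diol 12 and returns at 16. The primary hydroxyl of 12 would be silylated selectively (t-BuPh2SiCl, imidazole, CH2Cl2) to give the primary silyl ether F1. The MOM acetal would be removed as in step 11 to give the phenol F2. PPh3 and DIAD would then activate C3–OH, the only free alcohol, and O4 would displace it with inversion in a six-membered closure to give the silylated benzodioxane F3. With C9 capped, no seven-membered path exists. Bu4NF in THF would then give 16.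

Step 9. Payne rearrangement of the epoxy alcohol under aqueous base may precede the opening, so that the phenoxide enters at the terminal carbon. Partial ionisation at the electron-rich benzylic carbon may also erode the inversion. The fallback removes the free hydroxyl before the opening; it sets out from 7 and returns at 12. Compound 7 would be capped (i-Pr3SiCl, imidazole, DMF) to give the epoxy silyl ether F4, which cannot rearrange. The phenoxide of 11, generated with Cs2CO3 in DMF at 80 °C, would open it at the benzylic carbon with inversion to give the mono-silylated diol F5. Bu4NF in THF would then give 12.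

Step 7. The silyl group may migrate from O1 to O4 before alkylation, which would place the MOM group on the wrong oxygen, or the crowded inner phenol may react too slowly. The fallback blocks O1 with a sulfonate, which does not migrate; it sets out from obovatol 8 and returns at 11. TsCl (1 equiv) and Et3N in CH2Cl2 at −20 °C should sulfonylate the less hindered outer hydroxyl to give the monotosylate F6. MeOCH2Cl and K2CO3 in acetone would alkylate the inner phenol to give the tosyl MOM ether F7. KOH in MeOH/H2O at 60 °C would cleave the aryl sulfonate and give 11.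

**Further compounds**

F1 | step 12 | (2S,3R)-3-[5-allyl-3-(4-allylphenoxy)-2-(methoxymethoxy)phenoxy]-3-[7-(4-allylphenoxy)-2,2-dimethyl-1,3-benzodioxol-5-yl]-1-[(tert-butyldiphenylsilyl)oxy]propan-2-ol | CC(C)(C)[Si](c1ccccc1)(c1ccccc1)OC[C@H](O)[C@H](Oc1cc(CC=C)cc(Oc2ccc(CC=C)cc2)c1OCOC)c1cc(Oc2ccc(CC=C)cc2)c2OC(C)(C)Oc2c1
F2 | step 12 | (2S,3R)-3-[5-allyl-3-(4-allylphenoxy)-2-hydroxyphenoxy]-3-[7-(4-allylphenoxy)-2,2-dimethyl-1,3-benzodioxol-5-yl]-1-[(tert-butyldiphenylsilyl)oxy]propan-2-ol | CC(C)(C)[Si](c1ccccc1)(c1ccccc1)OC[C@H](O)[C@H](Oc1cc(CC=C)cc(Oc2ccc(CC=C)cc2)c1O)c1cc(Oc2ccc(CC=C)cc2)c2OC(C)(C)Oc2c1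
F3 | step 12 | tert-butyl{[(2R,3R)-7-allyl-5-(4-allylphenoxy)-2-[7-(4-allylphenoxy)-2,2-dimethyl-1,3-benzodioxol-5-yl]-2,3-dihydro-1,4-benzodioxin-3-yl]methoxy}diphenylsilane | C=CCc1ccc(Oc2cc([C@H]3Oc4cc(CC=C)cc(Oc5ccc(CC=C)cc5)c4O[C@@H]3CO[Si](c3ccccc3)(c3ccccc3)C(C)(C)C)cc3OC(C)(C)Oc23)cc1
F4 | step 9 | {[(2S,3S)-3-[7-(4-allylphenoxy)-2,2-dimethyl-1,3-benzodioxol-5-yl]oxiran-2-yl]methoxy}triisopropylsilane | CC(C)[Si](C(C)C)(C(C)C)OC[C@@H]1O[C@H]1c1cc(Oc2ccc(CC=C)cc2)c2OC(C)(C)Oc2c1
F5 | step 9 | (2S,3R)-3-[5-allyl-3-(4-allylphenoxy)-2-(methoxymethoxy)phenoxy]-3-[7-(4-allylphenoxy)-2,2-dimethyl-1,3-benzodioxol-5-yl]-1-[(triisopropylsilyl)oxy]propan-2-ol | CC(C)[Si](C(C)C)(C(C)C)OC[C@H](O)[C@H](Oc1cc(CC=C)cc(Oc2ccc(CC=C)cc2)c1OCOC)c1cc(Oc2ccc(CC=C)cc2)c2OC(C)(C)Oc2c1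
F6 | step 7 | 5-allyl-3-(4-allylphenoxy)-2-hydroxyphenyl 4-methylbenzenesulfonate | C=CCc1cc(OS(=O)(=O)c2ccc(C)cc2)c(O)c(Oc2ccc(CC=C)cc2)c1
F7 | step 7 | 5-allyl-3-(4-allylphenoxy)-2-(methoxymethoxy)phenyl 4-methylbenzenesulfonate | C=CCc1cc(OS(=O)(=O)c2ccc(C)cc2)c(OCOC)c(Oc2ccc(CC=C)cc2)c1
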